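**Plan**
- Retrosynthetic cuts: first the masking groups (three O-methyl groups, one O-triflyl group, one dioxolane), then both bonds that join the furan ring to the benzo ring, O1–C7a and C3a–C3, leaving an aryne and a trans-2,3-diaryl oxirane.
- Enabling feature: O1 and C3 sit on the neighbouring benzo carbons C7a and C3a, and C3a is flanked by the C4 oxygen. The aryne C3a≡C7a is therefore a 3-alkoxybenzyne that takes oxygen at C7a and carbon at C3a, and O1–C2–C3 is the three-membered ring of a stilbene oxide.
- Forward order: the benzo ring comes from 5-bromovanillin (ortho-silylaryl triflate, steps 1–3) and the oxirane from pterostilbene (triflation, Shi epoxidation, steps 4–5). Their union (step 6) O-arylates the epoxide and closes the dihydrofuran ring through the C3a–C3 bond; steps 7–9 unmask.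
- Stereochemistry: the Shi epoxidation sets C2 and C3. The C2–O bond is never broken, and C3 is carried over with retention (trans), which gives (2S,3S).

Key step: step 6

Assumption: the target descriptors correspond to the (2S,3S)-trans-2,3-diaryl-2,3-dihydrobenzofuran; 5-bromovanillin, pterostilbene, the D-fructose-derived Shi ketone and Bu4N[Ph3SiF2] are taken as commercial.

**Route**

Step 1
Reactants: 1 5-bromovanillin (3-bromo-4-hydroxy-5-methoxybenzaldehyde)
Product: 2 2-bromo-4-(1,3-dioxolan-2-yl)-6-methoxyphenol
Conditions: ethylene glycol (5 equiv), PPTS (cat.), toluene, reflux, Dean–Stark; Et3N quench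
Reagents that add atoms: ethylene glycol, OCCO
Why: Acid-catalysed acetalisation of the aldehyde (1,3-dioxolane formation) is driven by azeotropic removal of water and masks the formyl group against n-BuLi in step 3 and against the aryl anion in step 6; no stereocenter is formed.

Step 2
Reactants: 2 2-bromo-4-(1,3-dioxolan-2-yl)-6-methoxyphenol
Product: 3 [2-bromo-4-(1,3-dioxolan-2-yl)-6-methoxyphenoxy]trimethylsilane
Conditions: (Me3Si)2NH (0.6 equiv), THF, reflux; evaporate, use crude
Reagents that add atoms: hexamethyldisilazane, C[Si](C)(C)N[Si](C)(C)C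
Why: O-silylation of the phenol with hexamethyldisilazane gives the aryl trimethylsilyl ether with ammonia as the only by-product and sets up the oxygen-to-carbon silyl shift of step 3; no stereocenter is formed.

Step 3
Reactants: 3 [2-bromo-4-(1,3-dioxolan-2-yl)-6-methoxyphenoxy]trimethylsilane
Product: 6 4-(1,3-dioxolan-2-yl)-2-methoxy-6-(trimethylsilyl)phenyl trifluoromethanesulfonate, via aryllithium 4 (not isolated), via lithium phenolate 5 (not isolated)
Conditions: n-BuLi (1.1 equiv), THF, −78 °C; then PhNTf2 (1.2 equiv), −78 °C → rt; aq. NH4Cl work-up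
Reagents that add atoms: N-phenylbis(trifluoromethanesulfonimide), O=S(=O)(N(c1ccccc1)S(=O)(=O)C(F)(F)F)C(F)(F)F
Why: Bromine–lithium exchange gives aryllithium 4, which undergoes the 1,3 oxygen-to-carbon silyl migration (retro-Brook rearrangement) to phenolate 5, and triflation of this phenolate with PhNTf2 gives the ortho-silylaryl triflate, the standard fluoride-triggered aryne precursor; no stereocenter is formed.

Step 4
Reactants: 7 pterostilbene (4-[(E)-2-(3,5-dimethoxyphenyl)ethenyl]phenol)
Product: 8 4-[(E)-2-(3,5-dimethoxyphenyl)ethenyl]phenyl trifluoromethanesulfonate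
Conditions: Tf2O (1.2 equiv), pyridine (3 equiv), CH2Cl2, 0 °C
Reagents that add atoms: trifluoromethanesulfonic anhydride, O=S(=O)(OS(=O)(=O)C(F)(F)F)C(F)(F)F
Why: Sulfonylation of the phenol (triflate formation) protects the oxygen and turns the 4-oxyphenyl ring into an acceptor ring, which tames the acid sensitivity of the later epoxide and steers the bond cleavage in step 6; the E alkene is untouched.

Step 5
Reactants: 8 4-[(E)-2-(3,5-dimethoxyphenyl)ethenyl]phenyl trifluoromethanesulfonate
Product: 9 4-[(2R,3R)-3-(3,5-dimethoxyphenyl)oxiran-2-yl]phenyl trifluoromethanesulfonate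
Conditions: D-fructose-derived Shi ketone (0.3 equiv), KHSO5 (as 2KHSO5·KHSO4·K2SO4), K2CO3, Bu4NHSO4 (cat.), Na2B4O7 buffer, MeCN–CH2(OMe)2–H2O, 0 °C
Reagents that add atoms: potassium peroxymonosulfate, [K+].[O-]S(=O)(=O)OO
Why: Shi asymmetric epoxidation (chiral dioxirane from the ketone and KHSO5, spiro transition state) of the trans-1,2-diaryl alkene should deliver oxygen to the same face as with trans-stilbene and so give the (2R,3R)-epoxide, which sets the lasting C2 stereocenter and the relay stereocenter at C3.

Step 6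
Reactants: 6 4-(1,3-dioxolan-2-yl)-2-methoxy-6-(trimethylsilyl)phenyl trifluoromethanesulfonate (2 equiv), 9 4-[(2R,3R)-3-(3,5-dimethoxyphenyl)oxiran-2-yl]phenyl trifluoromethanesulfonate
Product: 12 4-[(2S,3S)-3-(3,5-dimethoxyphenyl)-6-(1,3-dioxolan-2-yl)-4-methoxy-2,3-dihydro-1-benzofuran-2-yl]phenyl trifluoromethanesulfonate, via aryne 10 (not isolated), via oxiranium betaine 11 (not isolated)
Conditions: Bu4N[Ph3SiF2] (2.2 equiv), toluene, 50 °C, slow addition of 6
Reagents that add atoms: none
Why: Proposed new method: fluoride converts 6 into the 3-methoxy aryne 10, whose triple bond is distorted by the inductively withdrawing methoxy group so that the epoxide oxygen of 9 adds at the carbon remote from OMe (future C7a) and the aryl anion develops at the carbon flanked by OMe (future C3a), giving betaine 11. In 11 the O-aryl oxiranium should break its bond to the carbon that carries the 3,5-dimethoxyphenyl group, because the 4-triflyloxyphenyl group on the other carbon is a strong acceptor without resonance donation and cannot support positive charge, and the aryl anion recombines with the developing benzylic cation to form the C3a–C3 bond. The closest known reaction type is the formal insertion of arynes into the benzylic C–O bond of styrene oxide to give 3-aryl-2,3-dihydrobenzofurans, which has not been shown for an enantioenriched trans-2,3-diaryl oxirane with transfer of configuration. The furan ring closes in a 5-endo mode at C3, and since a concerted backside displacement would be a stereoelectronically disallowed 5-endo-tet process, closure is expected to be an ionisation–recombination inside the contact ion pair on the face that the oxygen leaves, that is with retention. C2 keeps the configuration set in step 5 because its C–O bond is never broken, and C3 is set by this retentive collapse and, should the cation live long enough to rotate, by the preference of the 3,5-dimethoxyphenyl group to end up trans to the C2 aryl group. The step needs regioselectivity on the aryne, secured by the methoxy group next to the triple bond, regioselectivity on the epoxide, secured by the triflate, and ring closure faster than protonation of the aryl anion, which the aprotic medium supports.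

Step 7
Reactants: 12 4-[(2S,3S)-3-(3,5-dimethoxyphenyl)-6-(1,3-dioxolan-2-yl)-4-methoxy-2,3-dihydro-1-benzofuran-2-yl]phenyl trifluoromethanesulfonate
Product: 13 4-[(2S,3S)-3-(3,5-dimethoxyphenyl)-6-formyl-4-methoxy-2,3-dihydro-1-benzofuran-2-yl]phenyl trifluoromethanesulfonate
Conditions: 1 M aq. HCl, THF, rt
Reagents that add atoms: water, O
Why: Acid-catalysed hydrolysis of the dioxolane frees the aldehyde under conditions that leave the aryl triflate, the methyl ethers and the benzylic ether of the dihydrofuran untouched, the latter because its C2 aryl group is an acceptor; no stereocenter is affected.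

Step 8
Reactants: 13 4-[(2S,3S)-3-(3,5-dimethoxyphenyl)-6-formyl-4-methoxy-2,3-dihydro-1-benzofuran-2-yl]phenyl trifluoromethanesulfonate
Product: 14 4-[(2S,3S)-3-(3,5-dihydroxyphenyl)-6-formyl-4-hydroxy-2,3-dihydro-1-benzofuran-2-yl]phenyl trifluoromethanesulfonate
Conditions: BBr3 (8 equiv), CH2Cl2, −78 → 0 °C; then H2O, 0 °C
Reagents that add atoms: none
Why: Lewis-acid ether cleavage with BBr3 (aryl methyl ether demethylation by bromide attack on the boron-complexed methoxy groups) should free the three phenols while the aryl triflate is inert and the electron-poor C2 aryl group disfavours ionisation of the C2–O1 bond, so the trans stereocenters are kept.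

Step 9
Reactants: 14 4-[(2S,3S)-3-(3,5-dihydroxyphenyl)-6-formyl-4-hydroxy-2,3-dihydro-1-benzofuran-2-yl]phenyl trifluoromethanesulfonate
Product: 15 (2S,3S)-3-(3,5-dihydroxyphenyl)-4-hydroxy-2-(4-hydroxyphenyl)-2,3-dihydro-1-benzofuran-6-carbaldehyde
Conditions: Et4NOH (20% aq., 6 equiv), 1,4-dioxane, rt, argon; then aq. NH4Cl to pH 5
Reagents that add atoms: none
Why: Hydroxide attacks the sulfur of the aryl triflate (sulfonate ester hydrolysis by S–O cleavage) and releases the last phenol at room temperature without touching either stereocenter, giving the target after acidification.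

**Compound list**

1 | 5-bromovanillin (3-bromo-4-hydroxy-5-methoxybenzaldehyde) | COc1cc(C=O)cc(Br)c1O | starting material
2 | 2-bromo-4-(1,3-dioxolan-2-yl)-6-methoxyphenol | COc1cc(C2OCCO2)cc(Br)c1O | intermediate
3 | [2-bromo-4-(1,3-dioxolan-2-yl)-6-methoxyphenoxy]trimethylsilane | COc1cc(C2OCCO2)cc(Br)c1O[Si](C)(C)C | intermediate
4 | [5-(1,3-dioxolan-2-yl)-3-methoxy-2-(trimethylsilyloxy)phenyl]lithium | COc1cc(C2OCCO2)cc([Li])c1O[Si](C)(C)C | intermediate (not isolated)
5 | lithium 4-(1,3-dioxolan-2-yl)-2-methoxy-6-(trimethylsilyl)phenolate | [Li+].[O-]c1c(OC)cc(C2OCCO2)cc1[Si](C)(C)C | intermediate (not isolated)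
6 | 4-(1,3-dioxolan-2-yl)-2-methoxy-6-(trimethylsilyl)phenyl trifluoromethanesulfonate | COc1cc(C2OCCO2)cc([Si](C)(C)C)c1OS(=O)(=O)C(F)(F)F | intermediate
7 | pterostilbene, 4-[(E)-2-(3,5-dimethoxyphenyl)ethenyl]phenol | COc1cc(/C=C/c2ccc(O)cc2)cc(OC)c1 | starting material
8 | 4-[(E)-2-(3,5-dimethoxyphenyl)ethenyl]phenyl trifluoromethanesulfonate | COc1cc(/C=C/c2ccc(OS(=O)(=O)C(F)(F)F)cc2)cc(OC)c1 | intermediate
9 | 4-[(2R,3R)-3-(3,5-dimethoxyphenyl)oxiran-2-yl]phenyl trifluoromethanesulfonate | FC(F)(F)S(=O)(=O)Oc1ccc(cc1)[C@H]1O[C@@H]1c1cc(OC)cc(OC)c1 | intermediate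
10 | 5-(1,3-dioxolan-2-yl)-3-methoxybenzyne (1,2-didehydro-3-methoxy-5-(1,3-dioxolan-2-yl)benzene) | COC1=CC(C2OCCO2)=CC#C1 | intermediate (not isolated)
11 | oxiranium betaine: epoxide 9 arylated at oxygen by the aryne carbon remote from OMe, carbanion on the ring carbon between O+ and OMe, oxirane carbons as in 9 | COc1cc(C2OCCO2)cc([O+]3[C@H](c4ccc(OS(=O)(=O)C(F)(F)F)cc4)[C@H]3c3cc(OC)cc(OC)c3)[c-]1 | intermediate (not isolated)
12 | 4-[(2S,3S)-3-(3,5-dimethoxyphenyl)-6-(1,3-dioxolan-2-yl)-4-methoxy-2,3-dihydro-1-benzofuran-2-yl]phenyl trifluoromethanesulfonate | O1CCOC1c1cc(OC)c2c(c1)O[C@H](c1ccc(OS(=O)(=O)C(F)(F)F)cc1)[C@H]2c1cc(OC)cc(OC)c1 | intermediate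
13 | 4-[(2S,3S)-3-(3,5-dimethoxyphenyl)-6-formyl-4-methoxy-2,3-dihydro-1-benzofuran-2-yl]phenyl trifluoromethanesulfonate | O=Cc1cc(OC)c2c(c1)O[C@H](c1ccc(OS(=O)(=O)C(F)(F)F)cc1)[C@H]2c1cc(OC)cc(OC)c1 | intermediate
14 | 4-[(2S,3S)-3-(3,5-dihydroxyphenyl)-6-formyl-4-hydroxy-2,3-dihydro-1-benzofuran-2-yl]phenyl trifluoromethanesulfonate | O=Cc1cc(O)c2c(c1)O[C@H](c1ccc(OS(=O)(=O)C(F)(F)F)cc1)[C@H]2c1cc(O)cc(O)c1 | intermediate
15 | (2S,3S)-3-(3,5-dihydroxyphenyl)-4-hydroxy-2-(4-hydroxyphenyl)-2,3-dihydro-1-benzofuran-6-carbaldehyde | O=Cc1cc(O)c2c(c1)O[C@H](c1ccc(O)cc1)[C@H]2c1cc(O)cc(O)c1 | target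

**Step count and risks**

Total steps: 9. Longest linear sequence: 7 steps (1 → 2 → 3 → 6 → 12 → 13 → 14 → 15; steps 1, 2, 3, 6, 7, 8, 9). The stilbene branch (7 → 8 → 9) adds 2 steps before the union.

Steps most likely to fail:

1. Step 6 (bears the label).
   - What may go wrong: the weakly basic epoxide oxygen may be too slow to capture the aryne, which is then lost by self-reaction. The oxiranium may cleave at the other C–O bond and give the regioisomeric diaryl pattern. A hydride shift or proton transfer in the betaine may outrun ring closure.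
   - Fallback (known reactions only; sets out from 8, comes back at 13): 8 is epoxidised with the enantiomeric Shi ketone (made from L-sorbose) under the conditions of step 5, which should give 4-[(2S,3S)-3-(3,5-dimethoxyphenyl)oxiran-2-yl]phenyl trifluoromethanesulfonate F1. Commercial 3-hydroxy-5-methoxybenzaldehyde (COc1cc(O)cc(C=O)c1) is protected as 3-methoxy-5-(methoxymethoxy)benzaldehyde F2 (MOMCl, i-Pr2NEt, CH2Cl2) and then as 2-[3-methoxy-5-(methoxymethoxy)phenyl]-1,3-dioxolane F3 (ethylene glycol, PPTS, toluene, reflux). Directed ortho-lithiation of F3 (n-BuLi, THF, 0 °C) at the carbon between the two oxygen substituents gives [4-(1,3-dioxolan-2-yl)-2-methoxy-6-(methoxymethoxy)phenyl]lithium F4. In the presence of BF3·OEt2 at −78 °C, F4 should open F1 at the carbon bearing the 3,5-dimethoxyphenyl group, with inversion, to give 4-[(1R,2S)-2-(3,5-dimethoxyphenyl)-2-[4-(1,3-dioxolan-2-yl)-2-methoxy-6-(methoxymethoxy)phenyl]-1-hydroxyethyl]phenyl trifluoromethanesulfonate F5. Aqueous HCl in THF removes the methoxymethyl group and the dioxolane to give 4-[(1R,2S)-2-(3,5-dimethoxyphenyl)-2-(4-formyl-2-hydroxy-6-methoxyphenyl)-1-hydroxyethyl]phenyl trifluoromethanesulfonate F6. Mitsunobu cyclodehydration (PPh3, DIAD, THF, 0 °C) then closes the O1–C2 bond with inversion to give 13. The two inversions, at C3 on opening and at C2 on closure, turn the (2S,3S)-epoxide into the (2S,3S)-trans-dihydrobenzofuran.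

2. Step 8.
   - What may go wrong: Lewis-acid cleavage of the benzylic C2–O1 bond may open the dihydrofuran ring. Cleavage of the hindered C4 methyl ether may stop short. Material may be lost through bromination at the formyl carbon.
   - Fallback (sets out from 13, comes back at 15): the triflate is removed first (Et4NOH, dioxane, rt) to give (2S,3S)-3-(3,5-dimethoxyphenyl)-2-(4-hydroxyphenyl)-4-methoxy-2,3-dihydro-1-benzofuran-6-carbaldehyde F7, and the three methyl ethers are then cleaved with BBr3 (CH2Cl2, −78 → 0 °C) to give 15. With the free 4-hydroxyphenyl group at C2, any opening of the C2–O1 bond becomes a reversible para-quinone methide opening. It should reclose by conjugate addition of the C7a oxygen, under control of the fixed C3 stereocenter, to the trans isomer. The approach therefore changes from preventing ring opening to making it harmless.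

3. Step 9.
   - What may go wrong: once the phenoxide on the C2 aryl group has formed in aqueous base, elimination across C2–O1 to a para-quinone methide (ring opening, epimerisation at C2, addition of hydroxide) may compete with S–O cleavage. Oxidation or disproportionation of the phenoxide-rich aldehyde may also compete.
   - Fallback (sets out from 14, comes back at 15): Miyaura borylation of the aryl triflate (Pd(dppf)Cl2, bis(pinacolato)diboron, KOAc, dioxane, 80 °C) gives (2S,3S)-3-(3,5-dihydroxyphenyl)-4-hydroxy-2-[4-(4,4,5,5-tetramethyl-1,3,2-dioxaborolan-2-yl)phenyl]-2,3-dihydro-1-benzofuran-6-carbaldehyde F8. Oxidation of the carbon–boron bond (NaBO3·4H2O, THF–H2O, rt) then gives 15. The phenol oxygen is thus introduced by C–B oxidation under nearly neutral conditions instead of being unmasked with hydroxide.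

**Further compounds**

F1 | step 6 | 4-[(2S,3S)-3-(3,5-dimethoxyphenyl)oxiran-2-yl]phenyl trifluoromethanesulfonate | FC(F)(F)S(=O)(=O)Oc1ccc(cc1)[C@@H]1O[C@H]1c1cc(OC)cc(OC)c1
F2 | step 6 | 3-methoxy-5-(methoxymethoxy)benzaldehyde | COCOc1cc(C=O)cc(OC)c1
F3 | step 6 | 2-[3-methoxy-5-(methoxymethoxy)phenyl]-1,3-dioxolane | COCOc1cc(C2OCCO2)cc(OC)c1
F4 | step 6 | [4-(1,3-dioxolan-2-yl)-2-methoxy-6-(methoxymethoxy)phenyl]lithium | [Li]c1c(OC)cc(C2OCCO2)cc1OCOC
F5 | step 6 | 4-[(1R,2S)-2-(3,5-dimethoxyphenyl)-2-[4-(1,3-dioxolan-2-yl)-2-methoxy-6-(methoxymethoxy)phenyl]-1-hydroxyethyl]phenyl trifluoromethanesulfonate | O[C@@H](c1ccc(OS(=O)(=O)C(F)(F)F)cc1)[C@H](c1c(OC)cc(C2OCCO2)cc1OCOC)c1cc(OC)cc(OC)c1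
F6 | step 6 | 4-[(1R,2S)-2-(3,5-dimethoxyphenyl)-2-(4-formyl-2-hydroxy-6-methoxyphenyl)-1-hydroxyethyl]phenyl trifluoromethanesulfonate | O[C@@H](c1ccc(OS(=O)(=O)C(F)(F)F)cc1)[C@H](c1c(OC)cc(C=O)cc1O)c1cc(OC)cc(OC)c1
F7 | step 8 | (2S,3S)-3-(3,5-dimethoxyphenyl)-2-(4-hydroxyphenyl)-4-methoxy-2,3-dihydro-1-benzofuran-6-carbaldehyde | O=Cc1cc(OC)c2c(c1)O[C@H](c1ccc(O)cc1)[C@H]2c1cc(OC)cc(OC)c1
F8 | step 9 | (2S,3S)-3-(3,5-dihydroxyphenyl)-4-hydroxy-2-[4-(4,4,5,5-tetramethyl-1,3,2-dioxaborolan-2-yl)phenyl]-2,3-dihydro-1-benzofuran-6-carbaldehyde | O=Cc1cc(O)c2c(c1)O[C@H](c1ccc(B3OC(C)(C)C(C)(C)O3)cc1)[C@H]2c1cc(O)cc(O)c1
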